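**Retrosynthetic overview**

1. The last bond made is C12–O: acetate is delivered with allylic transposition (SN2′ under Mitsunobu activation) onto a butenolide carbinol. This creates the 12S centre trans to C13 and moves the olefin to the exocyclic 10E position.
2. The carbinol comes from a C10–C11 Michael–aldol/elimination union of a C16 aldehyde with a small 5-substituted butenolide.
3. The butenolide (the only ring, closed by lactonisation before the fragment union) comes from prenal and methyl propiolate; asymmetric alkynylation sets C13.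
4. The aldehyde comes from nerol (source of the 2Z olefin): methacrylate ester, singlet-oxygen ene reaction (C6–O), then Claisen rearrangement (6E olefin, C9–C10).

Assumption: the SMILES is read as 2Z,6E,10E with a trans (12S,13R) lactone (chain numbering: C1 = OCH2, C10 = alkylidene CH, C11 = lactone α-carbon, C12 = CH–OAc, C13 = ring CH–O, C14=C15 = propenyl), and (S,S)-ProPhenol is taken to give the (R)-carbinol in step 4 (otherwise its mirror-image ligand is used).

**Route**

Step 1
Reactants: 1 nerol; 2 methacryloyl chloride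
Product: 3 (2Z)-3,7-dimethylocta-2,6-dien-1-yl 2-methylprop-2-enoate (neryl methacrylate)
Conditions: Et3N, DMAP (5 mol%), CH2Cl2, 0 °C to rt
Reagents that add atoms: methacryloyl chloride (2), C=C(C)C(=O)Cl
Why: DMAP-catalysed acylation of a primary allylic alcohol with an acid chloride (nucleophilic acyl substitution) is fast at 0 °C and leaves the 2Z olefin untouched.

Step 2
Reactants: 3 neryl methacrylate
Product: 5 (2Z)-6-hydroxy-3,7-dimethylocta-2,7-dien-1-yl 2-methylprop-2-enoate (racemic), via secondary allylic hydroperoxide 4 (not isolated)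
Conditions: O2, visible light, tetraphenylporphyrin (0.2 mol%), CH2Cl2, 0 °C; then PPh3, 0 °C to rt; chromatography
Reagents that add atoms: dioxygen, O=O
Why: Schenck ene reaction of singlet oxygen at the electron-rich distal C6=C7 olefin (the ester-deactivated C2=C3 olefin and the methacrylate are much slower) gives the secondary hydroperoxide by H-abstraction from the cis methyl, about 1:1 with the tertiary regioisomer that is removed after PPh3 reduction; C6 is racemic but is destroyed in step 3.

Step 3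
Reactants: 5 allylic alcohol; 6 ethyl vinyl ether
Product: 8 (2Z,6E)-3,7-dimethyl-10-oxodeca-2,6-dien-1-yl 2-methylprop-2-enoate, via allyl vinyl ether 7 (not isolated)
Conditions: Hg(OAc)2 (20 mol%), ethyl vinyl ether (solvent), reflux, 24 h; filter, concentrate; toluene, BHT (1 mol%), 120 °C (sealed tube), 6 h
Reagents that add atoms: ethyl vinyl ether (6), C=COCC
Why: Vinyl ether exchange followed by Claisen [3,3] rearrangement through a chair with the C6 substituent equatorial forms the C8–C9 bond and the 6E trisubstituted olefin, while BHT suppresses methacrylate polymerisation.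

Step 4
Reactants: 9 3-methylbut-2-enal (prenal); 10 methyl propiolate
Product: 12 methyl (4R)-4-hydroxy-6-methylhept-5-en-2-ynoate, via alkynylzinc 11 (not isolated)
Conditions: Me2Zn (3 equiv), (S,S)-ProPhenol (10 mol%), Ph3P=O (20 mol%), toluene, 0 °C, 24 h; aq NH4Cl
Reagents that add atoms: methyl propiolate (10), C#CC(=O)OC
Why: Trost dinuclear zinc–ProPhenol asymmetric alkynylation delivers the alkynylzinc to one face of the enal inside the chiral dizinc pocket, setting the future C13 centre (R, typically at least 90% ee for enals).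

Step 5
Reactants: 12 propargylic alcohol
Product: 14 (5S)-5-(2-methylprop-1-en-1-yl)furan-2(5H)-one, via Z-hydroxy enoate 13 (not isolated)
Conditions: H2 (1 atm), Pd/CaCO3 poisoned with Pb(OAc)2 (Lindlar catalyst), quinoline, EtOAc, rt; then PPTS (5 mol%), CH2Cl2, rt
Reagents that add atoms: none
Why: Lindlar semi-hydrogenation (syn addition of H2) gives the Z-enoate whose cis γ-hydroxyl lactonises with loss of MeOH to close the lactone ring, leaving the carbinol centre and the trisubstituted olefin untouched (the R to S change is a CIP relabelling only).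

Step 6
Reactants: 14 butenolide (1.2 equiv); 8 aldehyde
Product: 18 (2Z,6E,10R)-10-hydroxy-3,7-dimethyl-10-[(5R)-5-(2-methylprop-1-en-1-yl)-2-oxo-2,5-dihydrofuran-3-yl]deca-2,6-dien-1-yl 2-methylprop-2-enoate, via lithium enolate 15 (not isolated), via selenide aldol 16 (not isolated), via selenoxide 17 (not isolated)
Conditions: PhSeH, n-BuLi, THF, −78 °C; 14, −78 °C, 30 min; 8, −78 °C, 1 h; AcOH quench; then NaIO4, NaHCO3, THF/MeOH/H2O, 0 °C to rt
Reagents that add atoms: none
Why: In this lithium phenylselenide-induced Morita–Baylis–Hillman surrogate (Michael–aldol, then selenoxide syn-elimination) PhSe− adds anti to the C13 side chain, the E(O) lactone enolate adds to the aldehyde anti to selenium through a Zimmerman–Traxler chair (anti aldol, hence 10R; any 10S epimer is removed by chromatography), the aldehyde reacts far faster than the methacrylate, and oxidation/elimination toward the acidic cis C11–H restores the butenolide.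

Step 7
Reactants: 18 butenolide carbinol; 19 acetic acid
Product: 21 (2Z,6E,10E)-10-[(4S,5R)-4-(acetyloxy)-5-(2-methylprop-1-en-1-yl)-2-oxooxolan-3-ylidene]-3,7-dimethyldeca-2,6-dien-1-yl 2-methylprop-2-enoate (CNP0152230.1), via alkoxyphosphonium acetate 20 (not isolated)
Conditions: PPh3 (1.5 equiv), DIAD (1.5 equiv), AcOH (3 equiv), toluene, −20 °C to rt
Reagents that add atoms: acetic acid (19), CC(=O)O
Why: Proposed new method: a dehydrative SN2′ acetoxylation of a cyclic (butenolide) Morita–Baylis–Hillman carbinol, in which the O-phosphonium at C10 is displaced with allylic transposition by its ion-paired acetate at the ring β-carbon C12; the closest known reaction is the SN2′ Mitsunobu esterification of acyclic acrylate-derived Morita–Baylis–Hillman alcohols (attack at an unsubstituted CH2 terminus), not yet shown for a ring terminus that becomes a stereocentre; acetate adds to C12 (a Michael position further activated by the adjacent oxyphosphonium) on the face anti to the C13 2-methylpropenyl group, giving the 12,13-trans (12S) acetate, and loss of Ph3P=O from the 10R centre on the same face (syn-SN2′ within the ion pair, or E1cB from a transient enolate with the C9 chain turned away from the enolate oxygen) places C9 anti to the carbonyl (10E); the step is irreversible and kinetically controlled, which matters because the endocyclic butenolide acetate is the thermodynamic isomer.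

**Compound list**

1 | nerol, (2Z)-3,7-dimethylocta-2,6-dien-1-ol | CC(C)=CCC/C(C)=C\CO | starting material
2 | methacryloyl chloride | C=C(C)C(=O)Cl | starting material
3 | (2Z)-3,7-dimethylocta-2,6-dien-1-yl 2-methylprop-2-enoate | C=C(C)C(=O)OC/C=C(/C)CCC=C(C)C | intermediate
4 | (2Z)-6-hydroperoxy-3,7-dimethylocta-2,7-dien-1-yl 2-methylprop-2-enoate (racemic, not isolated) | C=C(C)C(=O)OC/C=C(/C)CCC(OO)C(C)=C | intermediate
5 | (2Z)-6-hydroxy-3,7-dimethylocta-2,7-dien-1-yl 2-methylprop-2-enoate (racemic) | C=C(C)C(=O)OC/C=C(/C)CCC(O)C(C)=C | intermediate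
6 | ethyl vinyl ether | C=COCC | starting material
7 | (2Z)-6-(ethenyloxy)-3,7-dimethylocta-2,7-dien-1-yl 2-methylprop-2-enoate (racemic, not isolated) | C=C(C)C(=O)OC/C=C(/C)CCC(OC=C)C(C)=C | intermediate
8 | (2Z,6E)-3,7-dimethyl-10-oxodeca-2,6-dien-1-yl 2-methylprop-2-enoate | C=C(C)C(=O)OC/C=C(/C)CC/C=C(\C)CCC=O | intermediate
9 | 3-methylbut-2-enal (prenal) | CC(C)=CC=O | starting material
10 | methyl propiolate | C#CC(=O)OC | starting material
11 | methyl(3-methoxy-3-oxoprop-1-yn-1-yl)zinc (not isolated) | C[Zn]C#CC(=O)OC | intermediate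
12 | methyl (4R)-4-hydroxy-6-methylhept-5-en-2-ynoate | COC(=O)C#C[C@H](O)C=C(C)C | intermediate
13 | methyl (2Z,4S)-4-hydroxy-6-methylhepta-2,5-dienoate (not isolated) | COC(=O)/C=C\[C@H](O)C=C(C)C | intermediate
14 | (5S)-5-(2-methylprop-1-en-1-yl)furan-2(5H)-one | CC(C)=C[C@@H]1C=CC(=O)O1 | intermediate
15 | lithium (4S,5R)-5-(2-methylprop-1-en-1-yl)-4-(phenylselanyl)-4,5-dihydrofuran-2-olate (not isolated) | CC(C)=C[C@H]1OC(O[Li])=C[C@@H]1[Se]c1ccccc1 | intermediate
16 | (2Z,6E,10R)-10-hydroxy-3,7-dimethyl-10-[(3R,4S,5R)-5-(2-methylprop-1-en-1-yl)-2-oxo-4-(phenylselanyl)oxolan-3-yl]deca-2,6-dien-1-yl 2-methylprop-2-enoate (not isolated) | C=C(C)C(=O)OC/C=C(/C)CC/C=C(\C)CC[C@@H](O)[C@@H]1C(=O)O[C@H](C=C(C)C)[C@H]1[Se]c1ccccc1 | intermediate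
17 | Se-oxide of 16, (2Z,6E,10R)-10-[(3R,4S,5R)-4-(benzeneseleninyl)-5-(2-methylprop-1-en-1-yl)-2-oxooxolan-3-yl]-10-hydroxy-3,7-dimethyldeca-2,6-dien-1-yl 2-methylprop-2-enoate (not isolated) | C=C(C)C(=O)OC/C=C(/C)CC/C=C(\C)CC[C@@H](O)[C@@H]1C(=O)O[C@H](C=C(C)C)[C@H]1[Se](=O)c1ccccc1 | intermediate
18 | (2Z,6E,10R)-10-hydroxy-3,7-dimethyl-10-[(5R)-5-(2-methylprop-1-en-1-yl)-2-oxo-2,5-dihydrofuran-3-yl]deca-2,6-dien-1-yl 2-methylprop-2-enoate | C=C(C)C(=O)OC/C=C(/C)CC/C=C(\C)CC[C@@H](O)C1=C[C@@H](C=C(C)C)OC1=O | intermediate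
19 | acetic acid | CC(=O)O | starting material
20 | (10R)-O-triphenylphosphonio derivative of 18, acetate salt (not isolated) | C=C(C)C(=O)OC/C=C(/C)CC/C=C(\C)CC[C@@H](O[P+](c1ccccc1)(c1ccccc1)c1ccccc1)C1=C[C@@H](C=C(C)C)OC1=O.CC(=O)[O-] | intermediate
21 | (2Z,6E,10E)-10-[(4S,5R)-4-(acetyloxy)-5-(2-methylprop-1-en-1-yl)-2-oxooxolan-3-ylidene]-3,7-dimethyldeca-2,6-dien-1-yl 2-methylprop-2-enoate | C=C(C)C(=O)OC/C=C(/C)CC/C=C(\C)CC/C=C1/C(=O)O[C@H](C=C(C)C)[C@H]1OC(C)=O | target

**Step count and risks**

Total steps: 7. Longest linear sequence: 5 (steps 1, 2, 3, 6, 7 from nerol); the butenolide branch is steps 4 and 5.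

Steps most likely to fail:

Step 7 (the proposed new step). The risks are direct SN2 at C10 (giving the inverted, untransposed acetate), the 10Z isomer, and elimination to a dienyl butenolide. The fallback uses known chemistry (conjugate borylation, aldol, E1cB). It sets out from 14 (with 8) and comes back at 21. Copper-catalysed conjugate borylation of 14 (B2pin2, CuCl/Xantphos, NaOtBu, MeOH, THF) adds boron anti to the C13 side chain to give the trans β-boryl lactone F5. Oxidation with NaBO3·4H2O (retention) gives the trans β-hydroxy lactone F6, and TBSCl/imidazole gives the silyl ether F7. LiN(iPr)2 at −78 °C forms the lithium enolate F8, which adds to aldehyde 8 anti to the silyloxy group to give the aldol F9 (C10 epimers, both usable). MsCl/Et3N gives the mesylate F10, and DBU effects E1cB loss of mesylate (a far better leaving group than the ring silyloxy) to the E-alkylidene lactone F11. HF·pyridine gives the free C12 alcohol F12, and Ac2O/pyridine/DMAP gives 21.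

Step 6. The risks are poor anti-aldol selectivity at C10, retro-aldol, and selenolate or enolate addition to the methacrylate. The fallback replaces the Michael–aldol by a chemoselective Nozaki–Hiyama–Kishi coupling. It sets out from 14 (with 8) and comes back at 18. I2/pyridine in CH2Cl2 gives the α-iodobutenolide F2. CrCl2 with catalytic NiCl2 in DMF couples F2 to aldehyde 8 without base, giving 18 together with its 10S epimer F3. Dess–Martin oxidation of the mixture gives the ketone F4, and reduction with (S)-Me-CBS oxazaborolidine/catecholborane returns the 10R carbinol 18.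

Step 2. The ene reaction is inherently about 1:1 secondary to tertiary hydroperoxide, so the yield is capped near 45–50% and a separation is needed. The fallback replaces the ene reaction by epoxidation and base-promoted epoxide opening. It sets out from 3 and comes back at 5. mCPBA/NaHCO3 in CH2Cl2 at 0 °C epoxidises the electron-rich distal olefin selectively to give the 6,7-epoxide F1. Diethylaluminium 2,2,6,6-tetramethylpiperidide (Et2Al(TMP)) in toluene at 0 °C then abstracts a methyl proton to give the isopropenyl carbinol 5.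

**Further compounds**

F1 | step 2 | (2Z)-5-(3,3-dimethyloxiran-2-yl)-3-methylpent-2-en-1-yl 2-methylprop-2-enoate (racemic) | C=C(C)C(=O)OC/C=C(/C)CCC1OC1(C)C
F2 | step 6 | (5R)-3-iodo-5-(2-methylprop-1-en-1-yl)furan-2(5H)-one | IC1=C[C@@H](C=C(C)C)OC1=O
F3 | step 6 | (2Z,6E,10S)-10-hydroxy-3,7-dimethyl-10-[(5R)-5-(2-methylprop-1-en-1-yl)-2-oxo-2,5-dihydrofuran-3-yl]deca-2,6-dien-1-yl 2-methylprop-2-enoate | C=C(C)C(=O)OC/C=C(/C)CC/C=C(\C)CC[C@H](O)C1=C[C@@H](C=C(C)C)OC1=O
F4 | step 6 | (2Z,6E)-3,7-dimethyl-10-[(5R)-5-(2-methylprop-1-en-1-yl)-2-oxo-2,5-dihydrofuran-3-yl]-10-oxodeca-2,6-dien-1-yl 2-methylprop-2-enoate | C=C(C)C(=O)OC/C=C(/C)CC/C=C(\C)CCC(=O)C1=C[C@@H](C=C(C)C)OC1=O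
F5 | step 7 | (4S,5S)-5-(2-methylprop-1-en-1-yl)-4-(4,4,5,5-tetramethyl-1,3,2-dioxaborolan-2-yl)oxolan-2-one (4,5-trans) | CC(C)=C[C@H]1OC(=O)C[C@@H]1B1OC(C)(C)C(C)(C)O1
F6 | step 7 | (4S,5R)-4-hydroxy-5-(2-methylprop-1-en-1-yl)oxolan-2-one | CC(C)=C[C@H]1OC(=O)C[C@@H]1O
F7 | step 7 | (4S,5R)-4-[(tert-butyldimethylsilyl)oxy]-5-(2-methylprop-1-en-1-yl)oxolan-2-one | CC(C)=C[C@H]1OC(=O)C[C@@H]1O[Si](C)(C)C(C)(C)C
F8 | step 7 | lithium (4S,5R)-4-[(tert-butyldimethylsilyl)oxy]-5-(2-methylprop-1-en-1-yl)-4,5-dihydrofuran-2-olate | CC(C)=C[C@H]1OC(O[Li])=C[C@@H]1O[Si](C)(C)C(C)(C)C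
F9 | step 7 | (2Z,6E)-10-[(3S,4S,5R)-4-[(tert-butyldimethylsilyl)oxy]-5-(2-methylprop-1-en-1-yl)-2-oxooxolan-3-yl]-10-hydroxy-3,7-dimethyldeca-2,6-dien-1-yl 2-methylprop-2-enoate (C10 epimers) | C=C(C)C(=O)OC/C=C(/C)CC/C=C(\C)CCC(O)[C@@H]1C(=O)O[C@H](C=C(C)C)[C@H]1O[Si](C)(C)C(C)(C)C
F10 | step 7 | C10 methanesulfonate of F9 | C=C(C)C(=O)OC/C=C(/C)CC/C=C(\C)CCC(OS(C)(=O)=O)[C@@H]1C(=O)O[C@H](C=C(C)C)[C@H]1O[Si](C)(C)C(C)(C)C
F11 | step 7 | (2Z,6E,10E)-10-[(4S,5R)-4-[(tert-butyldimethylsilyl)oxy]-5-(2-methylprop-1-en-1-yl)-2-oxooxolan-3-ylidene]-3,7-dimethyldeca-2,6-dien-1-yl 2-methylprop-2-enoate | C=C(C)C(=O)OC/C=C(/C)CC/C=C(\C)CC/C=C1/C(=O)O[C@H](C=C(C)C)[C@H]1O[Si](C)(C)C(C)(C)C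
F12 | step 7 | (2Z,6E,10E)-10-[(4S,5R)-4-hydroxy-5-(2-methylprop-1-en-1-yl)-2-oxooxolan-3-ylidene]-3,7-dimethyldeca-2,6-dien-1-yl 2-methylprop-2-enoate | C=C(C)C(=O)OC/C=C(/C)CC/C=C(\C)CC/C=C1/C(=O)O[C@H](C=C(C)C)[C@H]1O
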